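**Plan**

- Retrosynthetic cuts: the lactone O–C1′ bond and the peroxide C6′–O bond of the side-chain bicycle; then C12–C13, which joins side chain and decalin; then the C6–O bond; last C13–C14 and the isopropyl group of ring C of abietic acid.
- Forward order: rings A and B come intact from abietic acid. Ring C is cut and re-closed as a 13,8α-δ-lactone, and an 18,6α-γ-lactone is closed by C–H oxidation. Both lactones are then opened, the C13 acid is exchanged for the side chain by decarboxylative alkenylation, and the 1,2-dioxane and finally the side-chain γ-lactone are closed.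
- Enabling feature: on the trans-fused rings A/B the 6α-hydroxyl (C6) and the 4α-methoxycarbonyl (C18 on C4) are both equatorial and peri to each other across C5. They are the opened form of a five-membered lactone C18–O–C6–C5–C4, and an oxidant held on the C18 carboxylate can reach only H6α.
- Stereochemistry: C4, C5, C9 and C10 come from abietic acid; C8 from α-face radical hydration; C6 from the directing carboxylate; C6′ from (R)-glycidol with one inversion; C4′ and C3′ from a Shi epoxidation whose tertiary carbon is then inverted by H2O2.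

Key step: step 7

Numbering: abietane numbers are kept for the decalin (C18 = carboxyl carbon on C4, α; C19 = 4β-methyl; C20 = 10β-methyl; C14 = carbon on C8; C11–C13 = chain on C9). C13a is the exocyclic CH2 on C13. The seven-carbon peroxide unit is C1′ (CH2O, later C=O), C2′ (CH2), C3′ (C(CH3)–O–O), C4′ (CH–O), C5′ (CH2), C6′ (CH–O–O, bonded to C13).

Assumption: the side-chain bicycle is built exactly as drawn, that is trans-fused (3′R,4′S) with C6′ R, the C13 chain being axial on the dioxane chair. This is not the arrangement a reversible conjugate addition would favour, so the three centres are set by stereospecific displacements and base is avoided once the β-peroxy lactone exists.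

**Route**

Step 1
Reactants: 1 abietic acid
Product: 2 13-oxo-13,14-secoabiet-7-en-14-al-18-oic acid
Conditions: O3 (1.0 equiv), CH2Cl2/MeOH, −78 °C; then Me2S, −78 °C → rt
Reagents that add atoms: ozone, [O-][O+]=O
Why: Ozonolysis with reductive work-up; the 13,14-alkene is the more electron-rich and less hindered end of the diene and should react first, after which the 7,8-alkene is part of an enal and deactivated, so one equivalent of ozone should open only ring C.

Step 2
Reactants: 2 13-oxo-13,14-secoabiet-7-en-14-al-18-oic acid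
Product: 3 C14 (E)-N-tosylhydrazone of 2
Conditions: TsNHNH2 (1.05 equiv), EtOH, rt
Reagents that add atoms: p-toluenesulfonyl hydrazide, Cc1ccc(cc1)S(=O)(=O)NN
Why: Hydrazone condensation, expected at the aldehyde because it is far more electrophilic than the hindered isopropyl ketone.

Step 3
Reactants: 3 C14 (E)-N-tosylhydrazone
Product: 5 13-oxo-13,14-secoabiet-8(14)-en-18-oic acid, via allylic diazene 4 (not isolated)
Conditions: catecholborane (3 equiv), CHCl3, 0 °C; then NaOAc·3H2O, 60 °C
Reagents that add atoms: none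
Why: Reductive 1,3-transposition of an enal tosylhydrazone: hydride adds to C14, loss of sulfinate gives the allylic diazene, and its retro-ene loss of N2 delivers hydrogen to C7 and moves the double bond to C8=C14; the hindered acid should only be borylated reversibly and the ketone should react much more slowly at 0 °C.

Step 4
Reactants: 5 13-oxo-13,14-secoabiet-8(14)-en-18-oic acid
Product: 6 8α-hydroxy-13-oxo-13,14-secoabietan-18-oic acid
Conditions: Co(acac)2 (20 mol %), PhSiH3, O2 (1 atm), THF, rt
Reagents that add atoms: dioxygen, O=O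
Why: Mukaiyama hydration (hydrogen-atom transfer, Markovnikov); the tertiary C8 radical should be trapped by O2 on the α face, away from the axial C20 methyl, giving the equatorial 8α-alcohol with the new C14 methyl axial.

Step 5
Reactants: 6 8α-hydroxy-13-oxo-13,14-secoabietan-18-oic acid
Product: 7 13-isopropyl ester of 8α-hydroxy-13,14-seco-15,16,17-trinorabietane-13,18-dioic acid
Conditions: mCPBA, Na2HPO4, CH2Cl2, rt
Reagents that add atoms: 3-chloroperbenzoic acid, OOC(=O)c1cccc(Cl)c1
Why: Baeyer–Villiger oxidation; the secondary isopropyl group migrates in preference to the primary C12 methylene, so oxygen is inserted on the isopropyl side, and the buffer keeps the tertiary alcohol from ionising.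

Step 6
Reactants: 7 13-isopropyl ester
Product: 9 13,14-seco-15,16,17-trinorabietan-13,8α-olid-18-oic acid, via hydroxy diacid 8 (not isolated)
Conditions: LiOH, THF/H2O, 40 °C; then 1 M HCl to pH 2; TsOH·H2O (cat.), CH2Cl2, rt
Reagents that add atoms: lithium hydroxide, [Li+].[OH-] (its oxygen can remain in the lactone carbonyl)
Why: Ester hydrolysis followed by acid-catalysed δ-lactonisation of the tertiary 8α-alcohol onto the unhindered C13 acid (trans-fused, both ring bonds equatorial), while the neopentyl C18 acid stays free.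

Step 7
Reactants: 9 13,14-seco-15,16,17-trinorabietan-13,8α-olid-18-oic acid
Product: 10 13,14-seco-15,16,17-trinorabietane-13,8α:18,6α-diolide
Conditions: [Mn(OTf)2(TIPSpdp)] (2 mol %; ligand enantiomer chosen to form the matched pair with 9; TIPSpdp = N,N′-bis[(5-triisopropylsilylpyridin-2-yl)methyl]-2,2′-bipyrrolidine), H2O2 (50% aq., 2 equiv, syringe pump), (CF3)2CHOH, 0 °C
Reagents that add atoms: none
Why: The C18 carboxylate binds manganese and assists O–O heterolysis of coordinated H2O2 to a high-valent manganese–oxo carboxylate, which abstracts the γ-hydrogen H6α through a seven-membered transition state (1,7-hydrogen transfer); the C6 radical is then captured by the bound carboxylate oxygen (rebound). The closest known reaction type is the carboxylic-acid-directed γ-C(sp3)–H lactonisation of methylene groups with manganese aminopyridine catalysts and H2O2 in fluorinated alcohols. The five-membered ring O–C6–C5–C4–C18 closes by intramolecular C6–O bond formation and is cis-bridged across C5 on the α face of ring B. The new stereocentre C6 carries its oxygen α because only the equatorial H6α lies peri to the equatorial C18 carboxylate; H6β sits beside the axial C19 methyl, out of reach. The step needs site selectivity over the other γ-position C2, which an equatorial carboxylate cannot bridge, and over the tertiary C5–H (β, wrong ring size) and C9–H (hindered and deactivated by the acyloxy-bearing C8). This is secured by the geometry of the bound carboxylate and by the electron-poor δ-lactone spectator.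

Step 8
Reactants: 10 13,8α:18,6α-diolide
Product: 12 dimethyl 6α,8α-dihydroxy-13,14-seco-15,16,17-trinorabietane-13,18-dioate, via dipotassium salt 11 (not isolated)
Conditions: KOH (2.2 equiv), MeOH/H2O, 60 °C; evaporate; MeI, DMF, 0 °C → rt
Reagents that add atoms: potassium hydroxide, [K+].[OH-]; iodomethane, CI
Why: Saponification of both lactones and O-alkylation of the two carboxylates (SN2 at methyl), which forms the hindered C18 methyl ester without a tetrahedral intermediate and without acidification, so neither hydroxy acid can re-lactonise.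

Step 9
Reactants: 12 dimethyl 6α,8α-dihydroxy diester
Product: 13 dimethyl 6α,8α-bis(triethylsilyloxy)-13,14-seco-15,16,17-trinorabietane-13,18-dioate
Conditions: Et3SiOTf (3 equiv), 2,6-lutidine, CH2Cl2, −40 → 0 °C
Reagents that add atoms: triethylsilyl trifluoromethanesulfonate, CC[Si](CC)(CC)OS(=O)(=O)C(F)(F)F
Why: Silyl ether formation with a silyl triflate, reactive enough for the hindered secondary C6 and the tertiary C8 hydroxyl; capping both stops either from attacking its neighbouring ester.

Step 10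
Reactants: 13 bis(triethylsilyl) ether diester
Product: 14 6α,8α-bis(triethylsilyloxy) C18 methyl ester C13 acid
Conditions: LiOH·H2O, THF/MeOH/H2O, rt; then 0.5 M HCl to pH 4, 0 °C
Reagents that add atoms: lithium hydroxide, [Li+].[OH-]
Why: Chemoselective saponification: the unhindered C13 ester is hydrolysed while the neopentyl C18 ester, flanked by the C6 silyl ether, should not react.

Step 11
Reactants: 14 C13 acid
Product: 15 N-(acyloxy)phthalimide (redox-active ester) of 14
Conditions: N-hydroxyphthalimide, DIC, DMAP (cat.), CH2Cl2, rt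
Reagents that add atoms: N-hydroxyphthalimide, ON1C(=O)c2ccccc2C1=O
Why: Carbodiimide esterification of the primary-chain acid to the redox-active ester.

Step 12
Reactants: 16 but-3-yn-1-ol
Product: 17 tert-butyl(but-3-yn-1-yloxy)dimethylsilane
Conditions: t-BuMe2SiCl, imidazole, CH2Cl2, rt
Reagents that add atoms: tert-butyldimethylsilyl chloride, CC(C)(C)[Si](C)(C)Cl
Why: Standard silylation of a primary alcohol.

Step 13
Reactants: 18 (R)-glycidol
Product: 19 (S)-4-methoxybenzyl glycidyl ether
Conditions: NaH, 4-MeOC6H4CH2Cl, Bu4NI (cat.), THF/DMF, 0 °C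
Reagents that add atoms: 4-methoxybenzyl chloride, COc1ccc(CCl)cc1
Why: Williamson etherification; the stereocentre is untouched (the descriptor changes only because the priorities change) and Payne rearrangement of glycidol alkoxide is degenerate.

Step 14
Reactants: 17 tert-butyl(but-3-yn-1-yloxy)dimethylsilane; 19 (S)-4-methoxybenzyl glycidyl ether
Product: 22 (2S,4E)-7-(tert-butyldimethylsilyloxy)-1-(4-methoxybenzyloxy)-5-methylhept-4-en-2-ol, via alkenylalane 20 (not isolated), via lithium alanate 21 (not isolated)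
Conditions: Me3Al, Cp2ZrCl2 (25 mol %), CH2Cl2, 0 °C → rt; evaporate; n-BuLi, hexane/THF, −78 °C; then 19, −78 → 0 °C
Reagents that add atoms: trimethylaluminium, C[Al](C)C
Why: Negishi zirconium-catalysed syn-carboalumination puts methyl on the internal and aluminium on the terminal alkyne carbon and so fixes the E geometry; the derived lithium alkenylalanate opens the epoxide at its CH2 terminus with retention of alkene geometry and without touching the glycidol centre, which becomes C6′ (S at this stage).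

Step 15
Reactants: 22 (2S,4E)-homoallylic alcohol
Product: 23 (4S)-2-(4-methoxyphenyl)-4-[(E)-5-(tert-butyldimethylsilyloxy)-3-methylpent-2-enyl]-1,3-dioxolane
Conditions: DDQ (1.2 equiv), 4 Å molecular sieves, CH2Cl2, 0 °C
Reagents that add atoms: none
Why: Oxidative 4-methoxybenzylidene acetal formation: the benzylic oxocarbenium made by DDQ under anhydrous conditions is trapped by the adjacent hydroxyl (the acetal carbon is formed as both epimers, which is of no consequence).

Step 16
Reactants: 23 4-methoxybenzylidene acetal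
Product: 24 (2S,4E)-7-(tert-butyldimethylsilyloxy)-2-(4-methoxybenzyloxy)-5-methylhept-4-en-1-ol
Conditions: i-Bu2AlH (3 equiv), CH2Cl2, −78 → 0 °C
Reagents that add atoms: none
Why: Regioselective reductive acetal opening: aluminium coordinates the less hindered primary oxygen and hydride goes to the acetal carbon, leaving the benzyl group on the secondary oxygen and freeing the primary alcohol.

Step 17
Reactants: 24 primary alcohol
Product: 25 (2S,4E)-7-(tert-butyldimethylsilyloxy)-2-(4-methoxybenzyloxy)-5-methylhept-4-enal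
Conditions: Dess–Martin periodinane, NaHCO3, CH2Cl2, 0 °C
Reagents that add atoms: none
Why: Dess–Martin oxidation under buffered, non-epimerising conditions; the aldehyde is used at once.

Step 18
Reactants: 25 α-alkoxy aldehyde
Product: 26 (3S,5E)-8-(tert-butyldimethylsilyloxy)-3-(4-methoxybenzyloxy)-6-methyloct-5-en-1-yne
Conditions: dimethyl (1-diazo-2-oxopropyl)phosphonate, K2CO3, MeOH, 0 °C → rt
Reagents that add atoms: dimethyl (1-diazo-2-oxopropyl)phosphonate, COP(=O)(OC)C(=[N+]=[N-])C(C)=O
Why: Ohira–Bestmann homologation (Seyferth–Gilbert type), mild enough to keep α-alkoxy aldehydes configurationally intact; the aldehyde carbon becomes C13.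

Step 19
Reactants: 26 terminal alkyne
Product: 28 (3S,5E)-2-bromo-8-(tert-butyldimethylsilyloxy)-3-(4-methoxybenzyloxy)-6-methylocta-1,5-diene, via α-alkenylalane 27 (not isolated)
Conditions: NiCl2(dppp) (3 mol %), i-Bu2AlH (1.3 equiv), THF, 0 °C → rt; then NBS, −78 → 0 °C
Reagents that add atoms: N-bromosuccinimide, BrN1C(=O)CCC1=O
Why: Nickel-catalysed Markovnikov (α-selective) hydroalumination of the terminal alkyne followed by bromodealumination gives the 2-bromo-1-alkene and leaves the acid-sensitive ethers alone.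

Step 20
Reactants: 15 redox-active ester; 28 bromoalkene
Product: 31 coupled (6′S)-4-methoxybenzyl ether with C12–C13 bond, via alkenyllithium 29 (not isolated), via alkenylzinc chloride 30 (not isolated)
Conditions: 28, t-BuLi (2 equiv), Et2O, −78 °C; ZnCl2 (THF), −78 °C → rt; then 15, Ni(acac)2 (10 mol %), 2,2′-bipyridine (10 mol %), THF/DMF, rt
Reagents that add atoms: none
Why: Nickel-catalysed decarboxylative alkenylation of a redox-active ester: single-electron reduction of 15 releases CO2 and the primary C12 radical, which is captured at nickel together with the alkenyl group of 30 and reductively eliminated to the C12–C13 bond; no stereocentre is involved.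

Step 21
Reactants: 31 coupled triene
Product: 32 (3′S,4′S)-epoxide of 31
Conditions: L-fructose-derived Shi ketone (30 mol %), KHSO5 (Oxone), K2CO3, Bu4NHSO4, MeCN/(MeO)2CH2/aq. Na2B4O7 buffer, 0 °C
Reagents that add atoms: potassium peroxymonosulfate, [K+].[O-]S(=O)(=O)OO
Why: Shi epoxidation (chiral dioxirane, spiro transition state); the electron-rich trisubstituted 3′,4′-alkene should react far faster than the 1,1-disubstituted C13 methylene, and the L-series ketone is the one expected to give the (S,S)-epoxide of an (E)-trisubstituted alkene.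

Step 22
Reactants: 32 (3′S,4′S)-epoxide
Product: 33 (6′S)-allylic alcohol epoxide
Conditions: DDQ, CH2Cl2/pH 7 buffer, 0 °C
Reagents that add atoms: none
Why: Oxidative cleavage of the 4-methoxybenzyl ether, orthogonal to the three silyl ethers and harmless to the epoxide.

Step 23
Reactants: 33 allylic alcohol
Product: 34 (6′S)-allylic mesylate epoxide
Conditions: MsCl, Et3N, CH2Cl2, −40 °C; cold work-up, used directly
Reagents that add atoms: methanesulfonyl chloride, CS(=O)(=O)Cl
Why: Sulfonylation of the only free hydroxyl, kept cold because the secondary allylic mesylate is prone to ionisation.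

Step 24
Reactants: 34 allylic mesylate epoxide
Product: 35 (3′R)-hydroperoxide (4′S)-alcohol (6′S)-mesylate
Conditions: H2O2 (anhydrous, in Et2O, 10 equiv), H3PMo12O40 (5 mol %), 0 °C → rt
Reagents that add atoms: hydrogen peroxide, OO
Why: Acid-catalysed perhydrolysis of a trisubstituted epoxide: H2O2 attacks the tertiary C3′ with inversion, giving the (3′R)-hydroperoxide anti to the (4′S)-alcohol; should H2O2 displace the mesylate first, the resulting C6′ hydroperoxide would open the epoxide at C3′ to the same dioxane.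

Step 25
Reactants: 35 hydroperoxy mesylate
Product: 36 (3′R,4′S,6′R)-1,2-dioxane with free 4′-hydroxyl
Conditions: Cs2CO3, DMF, −20 → 0 °C
Reagents that add atoms: none
Why: Intramolecular alkylation of a hydroperoxide (6-exo-tet SN2): the peroxide anion, much more acidic than the alcohol, displaces the allylic mesylate with inversion and so sets C6′ as R, independently of which chair the ring prefers.

Step 26
Reactants: 36 silylated 1,2-dioxane
Product: 37 6α,8α,4′,1′-tetraol
Conditions: HF·pyridine, THF/pyridine, 0 °C → rt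
Reagents that add atoms: none
Why: Fluoride-acid desilylation of all three silyl ethers, under conditions that leave dialkyl peroxides intact and generate no alkoxide next to the C18 ester.

Step 27
Reactants: 37 tetraol
Product: 40 CNP0162504.1, via hydroxy aldehyde 38 (not isolated), via lactol 39 (not isolated)
Conditions: TEMPO (0.2 equiv), PhI(OAc)2 (2.5 equiv), CH2Cl2, rt
Reagents that add atoms: none
Why: Oxoammonium (TEMPO/PhI(OAc)2) oxidation selective for the primary alcohol; the aldehyde is trapped by the 4′-hydroxyl as the lactol, which is oxidised on to the γ-lactone, trans-fused because both of its ring bonds are equatorial on the dioxane, and no base is present that could trigger retro-oxa-Michael loss of the peroxide.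

**Compound list**

1 | abietic acid (abieta-7,13-dien-18-oic acid) | CC(C)C1=CC2=CC[C@@H]3[C@](C)(CCC[C@@]3(C)C(=O)O)[C@H]2CC1 | starting material
2 | 13-oxo-13,14-secoabiet-7-en-14-al-18-oic acid (ring C opened: isopropyl ketone at C13, enal C14=O on C8, 7,8-ene) | CC(C)C(=O)CC[C@H]1C(C=O)=CC[C@@H]2[C@]1(C)CCC[C@@]2(C)C(=O)O | intermediate
3 | C14 (E)-N-tosylhydrazone of 2 | CC(C)C(=O)CC[C@H]1C(/C=N/NS(=O)(=O)c3ccc(C)cc3)=CC[C@@H]2[C@]1(C)CCC[C@@]2(C)C(=O)O | intermediate
4 | 14-diazenyl-13-oxo-13,14-secoabiet-7-en-18-oic acid (allylic diazene) | CC(C)C(=O)CC[C@H]1C(CN=N)=CC[C@@H]2[C@]1(C)CCC[C@@]2(C)C(=O)O | intermediate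
5 | 13-oxo-13,14-secoabiet-8(14)-en-18-oic acid (exocyclic methylene on C8) | CC(C)C(=O)CC[C@H]1C(=C)CC[C@@H]2[C@]1(C)CCC[C@@]2(C)C(=O)O | intermediate
6 | 8α-hydroxy-13-oxo-13,14-secoabietan-18-oic acid (8β-methyl; may be partly present as its six-membered hemiketal) | CC(C)C(=O)CC[C@@H]1[C@@]2(C)CCC[C@@](C)(C(=O)O)[C@@H]2CC[C@@]1(C)O | intermediate
7 | 13-isopropyl ester of 8α-hydroxy-13,14-seco-15,16,17-trinorabietane-13,18-dioic acid | CC(C)OC(=O)CC[C@@H]1[C@@]2(C)CCC[C@@](C)(C(=O)O)[C@@H]2CC[C@@]1(C)O | intermediate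
8 | 8α-hydroxy-13,14-seco-15,16,17-trinorabietane-13,18-dioic acid | OC(=O)CC[C@@H]1[C@@]2(C)CCC[C@@](C)(C(=O)O)[C@@H]2CC[C@@]1(C)O | intermediate
9 | 13,14-seco-15,16,17-trinorabietan-13,8α-olid-18-oic acid (trans-fused δ-lactone, free 4α-carboxyl) | O=C1CC[C@@H]2[C@@]3(C)CCC[C@@](C)(C(=O)O)[C@@H]3CC[C@@]2(C)O1 | intermediate
10 | 13,14-seco-15,16,17-trinorabietane-13,8α:18,6α-diolide (δ-lactone plus 18,6α-γ-lactone) | O=C1CC[C@@H]2[C@@]3(C)CCC[C@@](C)(C(=O)O4)[C@@H]3[C@@H]4C[C@@]2(C)O1 | intermediate
11 | dipotassium 6α,8α-dihydroxy-13,14-seco-15,16,17-trinorabietane-13,18-dioate | [K+].[K+].[O-]C(=O)CC[C@@H]1[C@@]2(C)CCC[C@@](C)(C(=O)[O-])[C@@H]2[C@@H](O)C[C@@]1(C)O | intermediate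
12 | dimethyl 6α,8α-dihydroxy-13,14-seco-15,16,17-trinorabietane-13,18-dioate | COC(=O)CC[C@@H]1[C@@]2(C)CCC[C@@](C)(C(=O)OC)[C@@H]2[C@@H](O)C[C@@]1(C)O | intermediate
13 | dimethyl 6α,8α-bis(triethylsilyloxy)-13,14-seco-15,16,17-trinorabietane-13,18-dioate | COC(=O)CC[C@@H]1[C@@]2(C)CCC[C@@](C)(C(=O)OC)[C@@H]2[C@@H](O[Si](CC)(CC)CC)C[C@@]1(C)O[Si](CC)(CC)CC | intermediate
14 | 18-methyl hydrogen 6α,8α-bis(triethylsilyloxy)-13,14-seco-15,16,17-trinorabietane-13,18-dioate (free C13 acid) | OC(=O)CC[C@@H]1[C@@]2(C)CCC[C@@](C)(C(=O)OC)[C@@H]2[C@@H](O[Si](CC)(CC)CC)C[C@@]1(C)O[Si](CC)(CC)CC | intermediate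
15 | N-(acyloxy)phthalimide of 14 at C13 | O=C(CC[C@@H]1[C@@]2(C)CCC[C@@](C)(C(=O)OC)[C@@H]2[C@@H](O[Si](CC)(CC)CC)C[C@@]1(C)O[Si](CC)(CC)CC)ON3C(=O)c4ccccc4C3=O | intermediate
16 | but-3-yn-1-ol | C#CCCO | starting material
17 | tert-butyl(but-3-yn-1-yloxy)dimethylsilane | C#CCCO[Si](C)(C)C(C)(C)C | intermediate
18 | (R)-glycidol | OC[C@@H]1CO1 | starting material
19 | (S)-4-methoxybenzyl glycidyl ether | COc1ccc(COC[C@@H]2CO2)cc1 | intermediate
20 | dimethyl[(E)-4-(tert-butyldimethylsilyloxy)-2-methylbut-1-enyl]alane | C[Al](C)/C=C(\C)CCO[Si](C)(C)C(C)(C)C | intermediate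
21 | lithium butyl(dimethyl)[(E)-4-(tert-butyldimethylsilyloxy)-2-methylbut-1-enyl]alanate | [Li+].CCCC[Al-](C)(C)/C=C(\C)CCO[Si](C)(C)C(C)(C)C | intermediate
22 | (2S,4E)-7-(tert-butyldimethylsilyloxy)-1-(4-methoxybenzyloxy)-5-methylhept-4-en-2-ol | COc1ccc(COC[C@@H](O)C/C=C(\C)CCO[Si](C)(C)C(C)(C)C)cc1 | intermediate
23 | (4S)-2-(4-methoxyphenyl)-4-[(E)-5-(tert-butyldimethylsilyloxy)-3-methylpent-2-enyl]-1,3-dioxolane (acetal carbon as both epimers) | COc1ccc(C2OC[C@H](C/C=C(\C)CCO[Si](C)(C)C(C)(C)C)O2)cc1 | intermediate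
24 | (2S,4E)-7-(tert-butyldimethylsilyloxy)-2-(4-methoxybenzyloxy)-5-methylhept-4-en-1-ol | OC[C@@H](OCc1ccc(OC)cc1)C/C=C(\C)CCO[Si](C)(C)C(C)(C)C | intermediate
25 | (2S,4E)-7-(tert-butyldimethylsilyloxy)-2-(4-methoxybenzyloxy)-5-methylhept-4-enal | O=C[C@@H](OCc1ccc(OC)cc1)C/C=C(\C)CCO[Si](C)(C)C(C)(C)C | intermediate
26 | (3S,5E)-8-(tert-butyldimethylsilyloxy)-3-(4-methoxybenzyloxy)-6-methyloct-5-en-1-yne | C#C[C@@H](OCc1ccc(OC)cc1)C/C=C(\C)CCO[Si](C)(C)C(C)(C)C | intermediate
27 | diisobutyl[(3S,5E)-8-(tert-butyldimethylsilyloxy)-3-(4-methoxybenzyloxy)-6-methylocta-1,5-dien-2-yl]alane | C=C([Al](CC(C)C)CC(C)C)[C@@H](OCc1ccc(OC)cc1)C/C=C(\C)CCO[Si](C)(C)C(C)(C)C | intermediate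
28 | (3S,5E)-2-bromo-8-(tert-butyldimethylsilyloxy)-3-(4-methoxybenzyloxy)-6-methylocta-1,5-diene | C=C(Br)[C@@H](OCc1ccc(OC)cc1)C/C=C(\C)CCO[Si](C)(C)C(C)(C)C | intermediate
29 | alkenyllithium from 28 (Li in place of Br) | [Li]C(=C)[C@@H](OCc1ccc(OC)cc1)C/C=C(\C)CCO[Si](C)(C)C(C)(C)C | intermediate
30 | alkenylzinc chloride from 29 | Cl[Zn]C(=C)[C@@H](OCc1ccc(OC)cc1)C/C=C(\C)CCO[Si](C)(C)C(C)(C)C | intermediate
31 | coupled triene: C18 methyl ester, 6α,8α-bis(triethylsilyloxy) decalin, chain C11–C12–C13(=CH2)–C6′H(O-4-methoxybenzyl, S)–C5′H2–C4′H=C3′(CH3)–C2′H2–C1′H2O-silyl, 3′,4′-alkene E | C=C(CC[C@@H]1[C@@]2(C)CCC[C@@](C)(C(=O)OC)[C@@H]2[C@@H](O[Si](CC)(CC)CC)C[C@@]1(C)O[Si](CC)(CC)CC)[C@@H](OCc1ccc(OC)cc1)C/C=C(\C)CCO[Si](C)(C)C(C)(C)C | intermediate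
32 | (3′S,4′S)-epoxide of 31 | C=C(CC[C@@H]1[C@@]2(C)CCC[C@@](C)(C(=O)OC)[C@@H]2[C@@H](O[Si](CC)(CC)CC)C[C@@]1(C)O[Si](CC)(CC)CC)[C@@H](OCc1ccc(OC)cc1)C[C@@H]1O[C@@]1(C)CCO[Si](C)(C)C(C)(C)C | intermediate
33 | (6′S)-allylic alcohol (3′S,4′S)-epoxide | C=C(CC[C@@H]1[C@@]2(C)CCC[C@@](C)(C(=O)OC)[C@@H]2[C@@H](O[Si](CC)(CC)CC)C[C@@]1(C)O[Si](CC)(CC)CC)[C@@H](O)C[C@@H]1O[C@@]1(C)CCO[Si](C)(C)C(C)(C)C | intermediate
34 | (6′S)-allylic mesylate (3′S,4′S)-epoxide | C=C(CC[C@@H]1[C@@]2(C)CCC[C@@](C)(C(=O)OC)[C@@H]2[C@@H](O[Si](CC)(CC)CC)C[C@@]1(C)O[Si](CC)(CC)CC)[C@@H](OS(C)(=O)=O)C[C@@H]1O[C@@]1(C)CCO[Si](C)(C)C(C)(C)C | intermediate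
35 | (3′R)-hydroperoxide (4′S)-alcohol (6′S)-mesylate | C=C(CC[C@@H]1[C@@]2(C)CCC[C@@](C)(C(=O)OC)[C@@H]2[C@@H](O[Si](CC)(CC)CC)C[C@@]1(C)O[Si](CC)(CC)CC)[C@@H](OS(C)(=O)=O)C[C@H](O)[C@](C)(OO)CCO[Si](C)(C)C(C)(C)C | intermediate
36 | (3′R,4′S,6′R)-1,2-dioxane: ring C6′–C5′–C4′(OH)–C3′(CH3)(CH2CH2O-silyl)–O–O, C6′ on C13; decalin as in 31 | C=C(CC[C@@H]1[C@@]2(C)CCC[C@@](C)(C(=O)OC)[C@@H]2[C@@H](O[Si](CC)(CC)CC)C[C@@]1(C)O[Si](CC)(CC)CC)[C@H]1C[C@H](O)[C@@](C)(CCO[Si](C)(C)C(C)(C)C)OO1 | intermediate
37 | tetraol: 6α,8α-dihydroxy C18 methyl ester decalin with (3′R,4′S,6′R)-4′-hydroxy-3′-(2-hydroxyethyl)-3′-methyl-1,2-dioxan-6′-yl on C13 | C=C(CC[C@@H]1[C@@]2(C)CCC[C@@](C)(C(=O)OC)[C@@H]2[C@@H](O)C[C@@]1(C)O)[C@H]1C[C@H](O)[C@@](C)(CCO)OO1 | intermediate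
38 | C1′ aldehyde of 37 | C=C(CC[C@@H]1[C@@]2(C)CCC[C@@](C)(C(=O)OC)[C@@H]2[C@@H](O)C[C@@]1(C)O)[C@H]1C[C@H](O)[C@@](C)(CC=O)OO1 | intermediate
39 | trans-fused lactol of 38 (C1′ as both epimers) | C=C(CC[C@@H]1[C@@]2(C)CCC[C@@](C)(C(=O)OC)[C@@H]2[C@@H](O)C[C@@]1(C)O)[C@H]1C[C@@H]2OC(O)C[C@@]2(C)OO1 | intermediate
40 | CNP0162504.1 | C=C(CC[C@@H]1[C@@]2(C)CCC[C@@](C)(C(=O)OC)[C@@H]2[C@@H](O)C[C@@]1(C)O)[C@H]1C[C@@H]2OC(=O)C[C@@]2(C)OO1 | target

**Step count and weak points**

Total step count: 27. Longest linear sequence: 19 steps (steps 1–11 and 20–27, from abietic acid); the side-chain branch runs through steps 12–19.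

Step 7. What may go wrong: the hindered tertiary carboxylate may bind the catalyst poorly, so that conversion stalls or non-directed oxidation at ring A methylenes and over-oxidation compete. Fallback, from 9 back to 10: the same C6–O bond is made by an amidyl-radical relay. Acid 9 is converted (oxalyl chloride, then ammonia at low temperature, where the δ-lactone should survive) into the C18 primary amide F1. Irradiation with PhI(OAc)2 and I2 forms the N-iodoamide F2, whose nitrogen radical abstracts H6α by 1,5-hydrogen transfer for the same geometric reason. Oxidation of the C6 radical and capture by the amide oxygen give the iminolactone F3, which aqueous HCl hydrolyses to bis-lactone 10.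

Step 25. What may go wrong: the secondary allylic mesylate may ionise, transpose to the primary allylic position or eliminate to a diene before the peroxide anion attacks (it must also survive the acidic step 24), and the product can fragment by Kornblum–DeLaMare deprotonation at C6′. Fallback, from 32 to 37: the hydroperoxide is installed before the leaving group and released only at the moment of ring closure. Epoxide 32, still carrying its 4-methoxybenzyl ether, is opened with H2O2 and H3PMo12O40 to the hydroxy hydroperoxide F4. Et3SiOTf and 2,6-lutidine cap both new functions, giving the triethylsilyl peroxide F5. DDQ frees the allylic alcohol F6 and MsCl at −40 °C gives the mesylate F7. Bu4NF buffered with acetic acid at −20 °C cleaves the O–Si bond of the silyl peroxide, and the peroxide anion displaces the mesylate as it forms. On warming with excess fluoride the remaining silyl ethers are removed, so the sequence rejoins the route at tetraol 37.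

Step 20. What may go wrong: the α-branched alkenylzinc may transmetalate slowly, so that the primary radical is lost to reduction or dimerisation of the redox-active ester, or the alkenyllithium may decompose before zinc exchange. Fallback, from 14 to 31: the polarity of the partners is changed so that no alkenyllithium is needed. Acid 14 undergoes iododecarboxylation (PhI(OAc)2, I2, hν) to the C12 primary iodide F8. Zinc insertion (Zn, LiCl, THF) gives the alkylzinc iodide F9, and a Negishi coupling with bromoalkene 28 (PdCl2(dppf), THF/DMF, 50 °C) gives 31.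

Further compounds
F1 | step 7 | C18 primary amide of 9 | O=C1CC[C@@H]2[C@@]3(C)CCC[C@@](C)(C(N)=O)[C@@H]3CC[C@@]2(C)O1
F2 | step 7 | N-iodoamide of F1 | O=C1CC[C@@H]2[C@@]3(C)CCC[C@@](C)(C(=O)NI)[C@@H]3CC[C@@]2(C)O1
F3 | step 7 | 18,6α-iminolactone (C18=NH in place of C18=O of 10) | O=C1CC[C@@H]2[C@@]3(C)CCC[C@@](C)(C(=N)O4)[C@@H]3[C@@H]4C[C@@]2(C)O1
F4 | step 25 | (3′R)-hydroperoxide (4′S)-alcohol with (6′S)-4-methoxybenzyl ether | C=C(CC[C@@H]1[C@@]2(C)CCC[C@@](C)(C(=O)OC)[C@@H]2[C@@H](O[Si](CC)(CC)CC)C[C@@]1(C)O[Si](CC)(CC)CC)[C@@H](OCc1ccc(OC)cc1)C[C@H](O)[C@](C)(OO)CCO[Si](C)(C)C(C)(C)C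
F5 | step 25 | 3′-triethylsilyl peroxide 4′-triethylsilyl ether of F4 | C=C(CC[C@@H]1[C@@]2(C)CCC[C@@](C)(C(=O)OC)[C@@H]2[C@@H](O[Si](CC)(CC)CC)C[C@@]1(C)O[Si](CC)(CC)CC)[C@@H](OCc1ccc(OC)cc1)C[C@H](O[Si](CC)(CC)CC)[C@](C)(OO[Si](CC)(CC)CC)CCO[Si](C)(C)C(C)(C)C
F6 | step 25 | (6′S)-allylic alcohol from F5 | C=C(CC[C@@H]1[C@@]2(C)CCC[C@@](C)(C(=O)OC)[C@@H]2[C@@H](O[Si](CC)(CC)CC)C[C@@]1(C)O[Si](CC)(CC)CC)[C@@H](O)C[C@H](O[Si](CC)(CC)CC)[C@](C)(OO[Si](CC)(CC)CC)CCO[Si](C)(C)C(C)(C)C
F7 | step 25 | (6′S)-allylic mesylate of F6 | C=C(CC[C@@H]1[C@@]2(C)CCC[C@@](C)(C(=O)OC)[C@@H]2[C@@H](O[Si](CC)(CC)CC)C[C@@]1(C)O[Si](CC)(CC)CC)[C@@H](OS(C)(=O)=O)C[C@H](O[Si](CC)(CC)CC)[C@](C)(OO[Si](CC)(CC)CC)CCO[Si](C)(C)C(C)(C)C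
F8 | step 20 | C12 primary iodide from 14 (I in place of CO2H) | ICC[C@@H]1[C@@]2(C)CCC[C@@](C)(C(=O)OC)[C@@H]2[C@@H](O[Si](CC)(CC)CC)C[C@@]1(C)O[Si](CC)(CC)CC
F9 | step 20 | alkylzinc iodide from F8 | I[Zn]CC[C@@H]1[C@@]2(C)CCC[C@@](C)(C(=O)OC)[C@@H]2[C@@H](O[Si](CC)(CC)CC)C[C@@]1(C)O[Si](CC)(CC)CC
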